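**Plan**

- Numbering (bicyclo[3.2.1]octane): C1 is the prenyl-bearing bridgehead, C2(=O)–C3(isobutyryl)=C4(OH) the enolised dione bridge, C5 the methyl-bearing bridgehead, C6 the CH carrying the hydroxyisopropyl group, C7 the CH2, C8 the bridging ketone.
- Cuts, in retrosynthetic order: the prenyl C=C (back to allyl), the tertiary C–OH bond (back to 2-propenyl), then C1–C7 and C5–C6 in one operation.
- Enabling feature: ring C1–C2–C3–C4–C5–C8 is a dearomatised acylphloroglucinol ring whose meta carbons C1 and C5 are spanned by the C7–C6 bridge. C7, C6 and the three hydroxyisopropyl carbons form one isoprene unit, so the bridge maps onto a 2-methylbut-2-ene-1,4-diyl bis-electrophile.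
- Forward order: the fully substituted arene (two steps) and the carbonate–acetate (three steps) are made separately. One palladium-catalysed double allylation then builds the cyclopentanone ring C1–C7–C6–C5–C8 onto the six-membered ring, and hydration and cross-metathesis finish the side chains.
- Stereochemistry: C1 comes from the chiral diphosphine–palladium catalyst in the first C–C bond formation, C5 from the geometric constraint of the two-atom bridge, and C6 from exo placement of the 2-propenyl group in the ring closure. No later step touches these centres.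

Key step: step 6

Remark: enolised β-triketones are written as one tautomer and the CIP descriptors refer to that tautomer; the (R,R)-diphosphine is taken to give the required sense at C1, and its mirror-image ligand is used with no other change if the induction proves opposite.

**Route**

Step 1
Reactants: 1 2,4,6-trihydroxytoluene; 2 isobutyryl chloride
Product: 3 1-(2,4,6-trihydroxy-3-methylphenyl)-2-methylpropan-1-one
Conditions: AlCl3 (3 equiv), PhNO2, rt → 60 °C; then ice/1 M HCl
Reagents that add atoms: none
Why: Friedel–Crafts acylation of the strongly activated triol takes place at one of its two equivalent free ring positions, and the aluminium-chelated aryl ketone formed is deactivated towards a second acylation.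

Step 2
Reactants: 3 1-(2,4,6-trihydroxy-3-methylphenyl)-2-methylpropan-1-one; 4 allyl bromide
Product: 5 1-[2,4,6-trihydroxy-3-methyl-5-(prop-2-en-1-yl)phenyl]-2-methylpropan-1-one
Conditions: 10% aq. KOH, 0 °C → rt, allyl bromide (1.0 equiv) added slowly; then 1 M HCl
Reagents that add atoms: none
Why: Base-mediated C-allylation of an acylphloroglucinol in water, where the solvated phenolate oxygens leave carbon as the nucleophilic site and the only unsubstituted ring carbon reacts first because it alone can rearomatise.

Step 3
Reactants: 6 prenol
Product: 7 methyl 3-methylbut-2-en-1-yl carbonate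
Conditions: ClCO2Me, pyridine, CH2Cl2, 0 °C
Reagents that add atoms: methyl chloroformate, COC(=O)Cl
Why: Pyridine-mediated acylation of a primary allylic alcohol by a chloroformate (carbonate formation).

Step 4
Reactants: 7 methyl 3-methylbut-2-en-1-yl carbonate
Product: 8 (2E)-4-hydroxy-3-methylbut-2-en-1-yl methyl carbonate
Conditions: SeO2 (cat.), t-BuOOH, salicylic acid (cat.), CH2Cl2, rt
Reagents that add atoms: tert-butyl hydroperoxide, CC(C)(C)OO; selenium dioxide, O=[Se]=O
Why: Catalytic SeO2 allylic oxidation (ene reaction followed by [2,3]-sigmatropic shift) of a trisubstituted alkene attacks the methyl group trans to the chain and so should give the E allylic alcohol, with the carbonate untouched.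

Step 5
Reactants: 8 (2E)-4-hydroxy-3-methylbut-2-en-1-yl methyl carbonate
Product: 9 (2E)-4-[(methoxycarbonyl)oxy]-2-methylbut-2-en-1-yl acetate
Conditions: Ac2O, pyridine, DMAP (cat.), CH2Cl2, 0 °C → rt
Reagents that add atoms: acetic anhydride, CC(=O)OC(C)=O
Why: DMAP-catalysed acetylation of the primary allylic alcohol, which leaves the two allylic termini with leaving groups of clearly different ionisation rate.

Step 6
Reactants: 5 1-[2,4,6-trihydroxy-3-methyl-5-(prop-2-en-1-yl)phenyl]-2-methylpropan-1-one; 9 (2E)-4-[(methoxycarbonyl)oxy]-2-methylbut-2-en-1-yl acetate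
Product: 11 (1R,5R,6S)-4-hydroxy-5-methyl-3-(2-methylpropanoyl)-6-(prop-1-en-2-yl)-1-(prop-2-en-1-yl)bicyclo[3.2.1]oct-3-ene-2,8-dione, via monoalkylated dienone 10 (not isolated)
Conditions: Pd2(dba)3·CHCl3 (2.5 mol %), (R,R)-DACH-phenyl diphosphine N,N'-[(1R,2R)-cyclohexane-1,2-diyl]bis[2-(diphenylphosphanyl)benzamide] (7.5 mol %), degassed THF, 9 (1.1 equiv) added slowly at 0 °C → rt, then 50 °C
Reagents that add atoms: none
Why: Proposed new method: zerovalent palladium should ionise the allylic carbonate first, the phloroglucinolate formed by the released methoxide should add through its allyl-bearing ring carbon to the unsubstituted CH2 terminus of the first π-allyl complex to give dienone 10, and ionisation of the allylic acetate should then let the methyl-bearing enol carbon attack the internal CH terminus of the second π-allyl complex, so that C1–C7 and C5–C6 form and the cyclopentanone ring C1–C7–C6–C5–C8 closes in the 5-exo mode in preference to 7-endo. The closest known reactions are the palladium-catalysed dearomative allylic annulation of acylphloroglucinols with 2-methylenepropane-1,3-diyl biscarbonates and the 5-exo Tsuji–Trost cyclisation of 1,3-dicarbonyl compounds onto a tethered allylic ester that gives 3-vinylcyclopentanones. C1 is set in the first alkylation, where the chiral pocket of the diphosphine selects one face of the planar nucleophile; C5 has no freedom, because the two-atom bridge can only reach the ring face from which it hangs; C6 is set in the closure, where the π-allyl faces interconvert through the CH2 terminus and the palladium-bearing 2-propenyl unit should take the exo side, away from the C2–C4 bridge. The order of ionisation rests on carbonate against acetate, O-allylated species are allylic vinylogous esters that should re-ionise and drain to the C-bonded bicycle, and the acyl-bearing carbon C3 is too stabilised and too crowded to compete in the closure. The one selectivity the substrate does not enforce is the choice between the allyl-bearing and the methyl-bearing carbon in the first, intermolecular alkylation; base-mediated gem-diprenylation of 3-methylacylphloroglucinols indicates that an allyl-bearing carbon is a competent site, and the regioisomeric bicycle, if formed, is a constitutional isomer that is removed at this stage.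

Step 7
Reactants: 11 (1R,5R,6S)-4-hydroxy-5-methyl-3-(2-methylpropanoyl)-6-(prop-1-en-2-yl)-1-(prop-2-en-1-yl)bicyclo[3.2.1]oct-3-ene-2,8-dione
Product: 12 (1R,5R,6R)-4-hydroxy-6-(2-hydroxypropan-2-yl)-5-methyl-3-(2-methylpropanoyl)-1-(prop-2-en-1-yl)bicyclo[3.2.1]oct-3-ene-2,8-dione
Conditions: Co(acac)2 (20 mol %), PhSiH3 (2 equiv), O2 (1 atm), THF, 0 °C → rt
Reagents that add atoms: dioxygen, O=O
Why: Mukaiyama hydration (cobalt-hydride hydrogen-atom transfer, then capture of the radical by O2) should give the Markovnikov tertiary alcohol at the 1,1-disubstituted 2-propenyl group, which forms a tertiary radical and reacts faster than the monosubstituted allyl group, without creating a stereocentre or disturbing C6.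

Step 8
Reactants: 12 (1R,5R,6R)-4-hydroxy-6-(2-hydroxypropan-2-yl)-5-methyl-3-(2-methylpropanoyl)-1-(prop-2-en-1-yl)bicyclo[3.2.1]oct-3-ene-2,8-dione
Product: 13 (1R,5R,6R)-4-hydroxy-6-(2-hydroxypropan-2-yl)-5-methyl-1-(3-methylbut-2-en-1-yl)-3-(2-methylpropanoyl)bicyclo[3.2.1]oct-3-ene-2,8-dione
Conditions: second-generation Grubbs catalyst RuCl2(=CHPh)(PCy3)(H2IMes) (5 mol %), 2-methylbut-2-ene (excess), CH2Cl2, 40 °C
Reagents that add atoms: 2-methylbut-2-ene, CC=C(C)C
Why: Olefin cross-metathesis of the monosubstituted allyl group with excess 2-methylbut-2-ene should convert allyl into prenyl with loss of propene, while the tertiary alcohol and the tetrasubstituted enol double bond take no part.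

**Compound list**

1 | 2,4,6-trihydroxytoluene (2-methylbenzene-1,3,5-triol) | Cc1c(O)cc(O)cc1O | starting material
2 | isobutyryl chloride (2-methylpropanoyl chloride) | CC(C)C(Cl)=O | starting material
3 | 1-(2,4,6-trihydroxy-3-methylphenyl)-2-methylpropan-1-one | CC(C)C(=O)c1c(O)cc(O)c(C)c1O | intermediate
4 | allyl bromide (3-bromoprop-1-ene) | C=CCBr | starting material
5 | 1-[2,4,6-trihydroxy-3-methyl-5-(prop-2-en-1-yl)phenyl]-2-methylpropan-1-one | CC(C)C(=O)c1c(O)c(C)c(O)c(CC=C)c1O | intermediate
6 | prenol (3-methylbut-2-en-1-ol) | CC(C)=CCO | starting material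
7 | methyl 3-methylbut-2-en-1-yl carbonate | COC(=O)OCC=C(C)C | intermediate
8 | (2E)-4-hydroxy-3-methylbut-2-en-1-yl methyl carbonate | COC(=O)OC/C=C(\C)CO | intermediate
9 | (2E)-4-[(methoxycarbonyl)oxy]-2-methylbut-2-en-1-yl acetate | COC(=O)OC/C=C(\C)COC(C)=O | intermediate
10 | (2E)-4-[(1S)-2,4-dihydroxy-5-methyl-3-(2-methylpropanoyl)-6-oxo-1-(prop-2-en-1-yl)cyclohexa-2,4-dien-1-yl]-2-methylbut-2-en-1-yl acetate | C=CC[C@@]1(C/C=C(\C)COC(C)=O)C(=O)C(C)=C(O)C(C(=O)C(C)C)=C1O | intermediate
11 | (1R,5R,6S)-4-hydroxy-5-methyl-3-(2-methylpropanoyl)-6-(prop-1-en-2-yl)-1-(prop-2-en-1-yl)bicyclo[3.2.1]oct-3-ene-2,8-dione (2-propenyl group exo, on the side of the C8 bridge) | C=CC[C@@]12C[C@@H](C(C)=C)[C@@](C)(C1=O)C(O)=C(C(=O)C(C)C)C2=O | intermediate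
12 | (1R,5R,6R)-4-hydroxy-6-(2-hydroxypropan-2-yl)-5-methyl-3-(2-methylpropanoyl)-1-(prop-2-en-1-yl)bicyclo[3.2.1]oct-3-ene-2,8-dione | C=CC[C@@]12C[C@@H](C(C)(C)O)[C@@](C)(C1=O)C(O)=C(C(=O)C(C)C)C2=O | intermediate
13 | (1R,5R,6R)-4-hydroxy-6-(2-hydroxypropan-2-yl)-5-methyl-1-(3-methylbut-2-en-1-yl)-3-(2-methylpropanoyl)bicyclo[3.2.1]oct-3-ene-2,8-dione | CC(C)=CC[C@@]12C[C@@H](C(C)(C)O)[C@@](C)(C1=O)C(O)=C(C(=O)C(C)C)C2=O | target

**Step count and risks**

Total: 8 steps. Longest linear sequence: 6 steps (6 → 7 → 8 → 9 → 11 → 12 → 13); the arene branch (1 → 3 → 5) joins at step 6.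

Steps most likely to fail:

Step 6. The first, intermolecular dearomatising alkylation may go to the methyl-bearing instead of the allyl-bearing ring carbon, which leads to the regioisomeric bicycle. The closure may also stop at an O-bonded dihydrofuran, or face selection by the catalyst may be poor. The fallback sets out from 5 and returns at 11, and uses known chemistry only. Compound 5 is C-prenylated with prenyl bromide in 10% aq. KOH at 0 °C, a base-mediated dearomatising alkylation of the kind used for gem-diprenylation of 3-methylacylphloroglucinols. This should give the racemic dienone 3,5-dihydroxy-2-methyl-6-(3-methylbut-2-en-1-yl)-4-(2-methylpropanoyl)-6-(prop-2-en-1-yl)cyclohexa-2,4-dien-1-one F1. The isomer alkylated at the methyl-bearing carbon is removed here, at a stable and isolable stage. Oxidative radical cyclisation with Mn(OAc)3·2H2O (2.2 equiv) and Cu(OAc)2·H2O (cat.) in AcOH at rt then generates the radical at the methyl-bearing carbon, which adds 5-exo to the prenyl double bond. Divalent copper oxidises the resulting tertiary radical to the 2-propenyl group, giving the racemic bicycle rac-11 F2. Preparative HPLC on a chiral stationary phase (amylose tris(3,5-dimethylphenylcarbamate)) separates the enantiomers and delivers 11.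

Step 7. Chemoselectivity between the 2-propenyl and the allyl group may erode, or the acidic enolised triketone may sequester cobalt and stall the hydrogen-atom transfer. The fallback sets out from 11 and returns at 12, and replaces the radical hydration by an ionic one. Oxymercuration with Hg(OAc)2 (1.0 equiv) in THF–H2O at 0 °C attacks the more nucleophilic 1,1-disubstituted alkene with Markovnikov orientation. It should give the organomercurial (acetato){2-hydroxy-2-[(1R,5R,6R)-4-hydroxy-5-methyl-3-(2-methylpropanoyl)-2,8-dioxo-1-(prop-2-en-1-yl)bicyclo[3.2.1]oct-3-en-6-yl]propyl}mercury F3. Brief demercuration with NaBH4 in aq. NaOH at 0 °C, where the triketone is protected as its enolate, then gives 12.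

Step 2. Over-allylation to a gem-diallyl dienone, dearomatising attack at the methyl-bearing carbon and O-allylation may all compete with the desired mono-C-allylation. The fallback sets out from 3 and returns at 5, and makes the C–C bond by a sigmatropic shift instead of direct alkylation. Allyl bromide with K2CO3 in acetone at rt should etherify the most acidic, non-chelated hydroxyl (para to the ketone) to give 1-[2,6-dihydroxy-3-methyl-4-(prop-2-en-1-yloxy)phenyl]-2-methylpropan-1-one F4. Aromatic Claisen rearrangement in N,N-diethylaniline at 190 °C then moves the allyl group to the only free ortho carbon and gives 5.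

Further compounds
F1 | step 6 | 3,5-dihydroxy-2-methyl-6-(3-methylbut-2-en-1-yl)-4-(2-methylpropanoyl)-6-(prop-2-en-1-yl)cyclohexa-2,4-dien-1-one (racemic) | C=CCC1(CC=C(C)C)C(=O)C(C)=C(O)C(C(=O)C(C)C)=C1O
F2 | step 6 | rac-11, racemic (1R,5R,6S)-4-hydroxy-5-methyl-3-(2-methylpropanoyl)-6-(prop-1-en-2-yl)-1-(prop-2-en-1-yl)bicyclo[3.2.1]oct-3-ene-2,8-dione (relative configuration shown) | C=CC[C@@]12C[C@@H](C(C)=C)[C@@](C)(C1=O)C(O)=C(C(=O)C(C)C)C2=O
F3 | step 7 | (acetato){2-hydroxy-2-[(1R,5R,6R)-4-hydroxy-5-methyl-3-(2-methylpropanoyl)-2,8-dioxo-1-(prop-2-en-1-yl)bicyclo[3.2.1]oct-3-en-6-yl]propyl}mercury (both epimers at the carbinol carbon) | C=CC[C@@]12C[C@@H](C(C)(O)C[Hg]OC(C)=O)[C@@](C)(C1=O)C(O)=C(C(=O)C(C)C)C2=O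
F4 | step 2 | 1-[2,6-dihydroxy-3-methyl-4-(prop-2-en-1-yloxy)phenyl]-2-methylpropan-1-one | CC(C)C(=O)c1c(O)cc(OCC=C)c(C)c1O
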